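**Plan**

- Numbering: ring B is C5–C10 and the quinone ring C is C8, C9, C11–C14. C10 carries a methyl group and the propanoate arm C1–C3, C5 carries the isopropenyl carbon C4, and C7 is the ring-B ketone.
- Cuts, in retrosynthetic order: the O-isopropyl mask at C12 and the oxidation levels at C3 and C7; ring C at C9–C11 and C8–C14 (alkenyllithium plus cyclobutenedione, then electrocyclic ring expansion); the C7–O bond (conjugate borylation of a C7=C8 enone); last, C4–C5 and C10–C1.
- Enabling feature: in ring B the methine C5 (isopropenyl) and the quaternary C10 (methyl, C1–C3 arm) are neighbours, with the arm trans to the isopropenyl group. This is what β-addition followed by anti α-alkylation leaves on a 2-methylcyclohexenone whose carbonyl carbon becomes C9.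
- Forward order: the six-membered ring B is bought. Step 1 makes C4–C5 and C10–C1. C7 and C3 are oxygenated through two C–B bonds. Ring C is closed last by 4π opening and 6π closure of a 4-alkenyl-4-hydroxycyclobutenone, which brings in C11–C14 with the C12 oxygen and the isopropyl group already in place.
- Stereochemistry: C5 comes from the chiral diphosphine on copper, and C10 is relayed from C5 by anti alkylation. The target has no other stereocentre, and neither centre can epimerise (C10 is quaternary, C5 is β to every carbonyl).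

Key step: step 1

Assumption: the ferrocenyl diphosphine is defined as the antipode that gives (S)-configured C5; the choice is to be checked on the first run. The transient C7 centre is drawn throughout as the expected isomer trans to isopropenyl, and its epimer would converge when C7 becomes a carbonyl.

**Route**

Step 1
Reactants: 1 2-methylcyclohex-2-en-1-one; 2 isopropenylmagnesium bromide; 3 allyl iodide
Product: 5 (2S,3S)-2-allyl-2-methyl-3-(prop-1-en-2-yl)cyclohexan-1-one, via bromomagnesium enolate 4 (not isolated)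
Conditions: CuBr·SMe2 (5 mol %), the appropriate enantiomer of 1-[2-(diphenylphosphino)ferrocenyl]ethyldicyclohexylphosphine (Josiphos, 6 mol %), t-BuOMe, −78 °C, slow addition of 2; then DMPU, 3, −78 → 0 °C
Reagents that add atoms: none
Why: Transmetalation of 2 to the diphosphine-bound monovalent copper bromide gives a chiral alkenylcuprate that π-complexes enone 1, adds at C5 through a σ-bound trivalent copper species and reductively eliminates to form C4–C5, leaving magnesium enolate 4 with its double bond fixed between C9 and C10; SN2 attack of this enolate on allyl iodide, accelerated by DMPU, then forms C10–C1. The closest known reaction type is the copper-catalysed asymmetric conjugate addition of Grignard reagents to cyclic enones with in-flask alkylation of the enolate. No ring is closed: the six-membered ring B is already present in 1 and only two exocyclic bonds are made. The C5 configuration is set by the chiral ligand on copper (reagent control), and the C10 configuration by the substrate, because allyl iodide approaches the enolate face opposite the neighbouring isopropenyl group, which puts allyl trans and methyl cis to it. The step needs 1,4- over 1,2-addition (secured by copper catalysis, low temperature and slow addition of 2), C-allylation at C10 before proton transfer can move the enolate towards C8 (secured by the reactive iodide and the polar additive), and a single alkylation, which the methyl group already on C10 of 1 guarantees because the alkylated carbon becomes quaternary.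

Step 2
Reactants: 5 (2S,3S)-2-allyl-2-methyl-3-(prop-1-en-2-yl)cyclohexan-1-one
Product: 6 (5S,6S)-6-allyl-6-methyl-5-(prop-1-en-2-yl)cyclohex-2-en-1-one
Conditions: LiN(iPr)2, THF, −78 °C; then N-tert-butylbenzenesulfinimidoyl chloride, −78 °C
Reagents that add atoms: none
Why: Mukaiyama dehydrogenation, in which the lithium enolate can form only towards C8 because C10 is quaternary, and S-sulfinimidoylation followed by syn elimination of the sulfenamide gives the C7=C8 enone at low temperature without palladium, so the allyl and isopropenyl groups and both stereocentres are left alone.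

Step 3
Reactants: 6 (5S,6S)-6-allyl-6-methyl-5-(prop-1-en-2-yl)cyclohex-2-en-1-one
Product: 7 (2S,3S,5R)-2-allyl-2-methyl-3-(prop-1-en-2-yl)-5-(4,4,5,5-tetramethyl-1,3,2-dioxaborolan-2-yl)cyclohexan-1-one
Conditions: CuCl (5 mol %), NaOtBu (10 mol %), bis[2-(diphenylphosphino)phenyl] ether (5 mol %), B2pin2, MeOH, THF, 23 °C
Reagents that add atoms: bis(pinacolato)diboron, CC1(C)OB(OC1(C)C)B1OC(C)(C)C(C)(C)O1
Why: Copper-catalysed conjugate borylation of an enone, in which the phosphine–copper–boryl species adds boron to C7 and methanol protonates the copper enolate; axial attack anti to the equatorial C5 isopropenyl group should place boron trans to it (a centre that is erased later), and the unactivated terminal alkenes should not react.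

Step 4
Reactants: 7 (2S,3S,5R)-2-allyl-2-methyl-3-(prop-1-en-2-yl)-5-(4,4,5,5-tetramethyl-1,3,2-dioxaborolan-2-yl)cyclohexan-1-one
Product: 9 (2S,3S,5R)-5-hydroxy-2-(3-hydroxypropyl)-2-methyl-3-(prop-1-en-2-yl)cyclohexan-1-one, via bis(pinacol boronate) 8 (not isolated)
Conditions: pinacolborane, RhCl(PPh3)3 (2 mol %), CH2Cl2, 23 °C; then NaBO3·4H2O, THF/H2O, 23 °C
Reagents that add atoms: sodium perborate tetrahydrate, B(=O)O[O-].O.O.O.O.[Na+]
Why: Rhodium-catalysed anti-Markovnikov hydroboration followed by perborate oxidation, in which the catalysed addition of pinacolborane is far faster at the monosubstituted allyl alkene than at the 1,1-disubstituted isopropenyl group or the hindered ketone, and perborate oxidises both C–B bonds with retention under conditions mild enough to keep the β-hydroxy ketone from dehydrating.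

Step 5
Reactants: 9 (2S,3S,5R)-5-hydroxy-2-(3-hydroxypropyl)-2-methyl-3-(prop-1-en-2-yl)cyclohexan-1-one
Product: 10 (2S,3S,5R)-5-{[tert-butyl(dimethyl)silyl]oxy}-2-(3-{[tert-butyl(dimethyl)silyl]oxy}propyl)-2-methyl-3-(prop-1-en-2-yl)cyclohexan-1-one
Conditions: TBSCl, imidazole, DMF, 23 °C
Reagents that add atoms: tert-butyl(chloro)dimethylsilane, CC(C)(C)[Si](C)(C)Cl
Why: Standard silylation of a primary and a secondary alcohol, chosen because both silyl ethers withstand n-BuLi and heating at 110 °C and can later be removed together with fluoride.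

Step 6
Reactants: 10 (2S,3S,5R)-5-{[tert-butyl(dimethyl)silyl]oxy}-2-(3-{[tert-butyl(dimethyl)silyl]oxy}propyl)-2-methyl-3-(prop-1-en-2-yl)cyclohexan-1-one
Product: 11 N'-[(1E,2S,3S,5R)-5-{[tert-butyl(dimethyl)silyl]oxy}-2-(3-{[tert-butyl(dimethyl)silyl]oxy}propyl)-2-methyl-3-(prop-1-en-2-yl)cyclohexylidene]-2,4,6-tri(propan-2-yl)benzenesulfonohydrazide
Conditions: 2,4,6-triisopropylbenzenesulfonohydrazide, PPTS (cat.), THF, 23 °C
Reagents that add atoms: 2,4,6-tri(propan-2-yl)benzenesulfonohydrazide, CC(C)c1cc(C(C)C)c(S(=O)(=O)NN)c(C(C)C)c1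
Why: Condensation of a ketone with an arenesulfonyl hydrazide, known for 2,2-disubstituted cyclohexanones, in which the sulfonamide nitrogen should settle anti to the quaternary C10 and therefore syn to the C8 methylene whose proton is removed in the Shapiro step.

Step 7
Reactants: 12 diisopropyl squarate; 13 isopropylmagnesium chloride
Product: 15 3-(propan-2-yloxy)-4-(propan-2-yl)cyclobut-3-ene-1,2-dione, via squarate 1,2-adduct 14 (not isolated)
Conditions: THF, −78 °C; NH4Cl (aq); then 12 M HCl (cat.), CH2Cl2, 23 °C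
Reagents that add atoms: water, O
Why: 1,2-Addition of an organomagnesium reagent to a squarate ester followed by acid-induced ionisation of the tertiary alcohol and hydrolysis of the resulting alkoxy-stabilised cation with loss of propan-2-ol, the standard preparation of 3-alkoxy-4-alkylcyclobutenediones.

Step 8
Reactants: 11 N'-[(1E,2S,3S,5R)-5-{[tert-butyl(dimethyl)silyl]oxy}-2-(3-{[tert-butyl(dimethyl)silyl]oxy}propyl)-2-methyl-3-(prop-1-en-2-yl)cyclohexylidene]-2,4,6-tri(propan-2-yl)benzenesulfonohydrazide; 15 3-(propan-2-yloxy)-4-(propan-2-yl)cyclobut-3-ene-1,2-dione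
Product: 17 4-[(3R,5S,6S)-3-{[tert-butyl(dimethyl)silyl]oxy}-6-(3-{[tert-butyl(dimethyl)silyl]oxy}propyl)-6-methyl-5-(prop-1-en-2-yl)cyclohex-1-en-1-yl]-4-hydroxy-3-(propan-2-yloxy)-2-(propan-2-yl)cyclobut-2-en-1-one (both epimers at the carbinol carbon), via alkenyllithium 16 (not isolated)
Conditions: n-BuLi (2.2 equiv), THF, −78 → 0 °C; then 15, −78 °C; NH4Cl (aq)
Reagents that add atoms: none
Why: Shapiro reaction, in which the hydrazone dianion loses sulfinate and N2 to give the C8=C9 alkenyllithium 16, which adds to the carbonyl of 15 next to the alkoxy-bearing carbon (the other carbonyl is a deactivated vinylogous ester), as is general for alkenyl- and aryllithium reagents with 3-alkoxycyclobutenediones; the new carbinol centre forms without control and is destroyed in step 9.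

Step 9
Reactants: 17 4-[(3R,5S,6S)-3-{[tert-butyl(dimethyl)silyl]oxy}-6-(3-{[tert-butyl(dimethyl)silyl]oxy}propyl)-6-methyl-5-(prop-1-en-2-yl)cyclohex-1-en-1-yl]-4-hydroxy-3-(propan-2-yloxy)-2-(propan-2-yl)cyclobut-2-en-1-one
Product: 19 (5S,6S,8R)-8-{[tert-butyl(dimethyl)silyl]oxy}-5-(3-{[tert-butyl(dimethyl)silyl]oxy}propyl)-5-methyl-2-(propan-2-yl)-3-(propan-2-yloxy)-6-(prop-1-en-2-yl)-5,6,7,8-tetrahydronaphthalene-1,4-dione, via hydroquinone 18 (not isolated)
Conditions: toluene, 110 °C; then Ag2O, Et2O, 23 °C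
Reagents that add atoms: none
Why: Moore rearrangement, in which 4π electrocyclic opening with the hydroxyl group rotating outward gives a dienylketene whose alkenyl terminus C8 lies next to the ketene carbon, 6π closure forms C8–C14 and tautomerisation gives hydroquinone 18, which Ag2O oxidises to the quinone; the regiochemistry of step 8 fixes C11 next to C9, the alkoxy group at C12 and the isopropyl group at C13.

Step 10
Reactants: 19 (5S,6S,8R)-8-{[tert-butyl(dimethyl)silyl]oxy}-5-(3-{[tert-butyl(dimethyl)silyl]oxy}propyl)-5-methyl-2-(propan-2-yl)-3-(propan-2-yloxy)-6-(prop-1-en-2-yl)-5,6,7,8-tetrahydronaphthalene-1,4-dione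
Product: 20 (5S,6S,8R)-8-hydroxy-5-(3-hydroxypropyl)-5-methyl-2-(propan-2-yl)-3-(propan-2-yloxy)-6-(prop-1-en-2-yl)-5,6,7,8-tetrahydronaphthalene-1,4-dione
Conditions: HF·pyridine, pyridine, THF, 0 → 23 °C
Reagents that add atoms: none
Why: Fluoride-mediated cleavage of both silyl ethers under buffered acidic conditions, preferred to basic fluoride sources because alkoxyquinones are sensitive to base.

Step 11
Reactants: 20 (5S,6S,8R)-8-hydroxy-5-(3-hydroxypropyl)-5-methyl-2-(propan-2-yl)-3-(propan-2-yloxy)-6-(prop-1-en-2-yl)-5,6,7,8-tetrahydronaphthalene-1,4-dione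
Product: 21 3-[(1S,2S)-1-methyl-4,5,8-trioxo-6-(propan-2-yl)-7-(propan-2-yloxy)-2-(prop-1-en-2-yl)-1,2,3,4,5,8-hexahydronaphthalen-1-yl]propanoic acid
Conditions: CrO3, H2SO4 (aq), acetone, 0 °C
Reagents that add atoms: water, O
Why: Jones oxidation, in which hexavalent chromium takes the primary alcohol through the aldehyde hydrate to the acid and the C7 carbinol to the ketone in one operation, removing the transient C7 centre, while the quinone, the fully substituted vinylogous ester and the isopropenyl group should tolerate brief exposure at 0 °C.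

Step 12
Reactants: 21 3-[(1S,2S)-1-methyl-4,5,8-trioxo-6-(propan-2-yl)-7-(propan-2-yloxy)-2-(prop-1-en-2-yl)-1,2,3,4,5,8-hexahydronaphthalen-1-yl]propanoic acid
Product: 22 methyl 3-[(1S,2S)-1-methyl-4,5,8-trioxo-6-(propan-2-yl)-7-(propan-2-yloxy)-2-(prop-1-en-2-yl)-1,2,3,4,5,8-hexahydronaphthalen-1-yl]propanoate
Conditions: Me3SiCHN2, MeOH/toluene, 0 °C
Reagents that add atoms: trimethylsilyldiazomethane, C[Si](C)(C)C=[N+]=[N-]
Why: Esterification of a carboxylic acid with a diazoalkane, selective because the C12 oxygen is still masked as its isopropyl ether and the fully substituted quinone double bonds offer no site for dipolar cycloaddition.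

Step 13
Reactants: 22 methyl 3-[(1S,2S)-1-methyl-4,5,8-trioxo-6-(propan-2-yl)-7-(propan-2-yloxy)-2-(prop-1-en-2-yl)-1,2,3,4,5,8-hexahydronaphthalen-1-yl]propanoate
Product: 23 methyl 3-[(1S,2S)-7-hydroxy-1-methyl-4,5,8-trioxo-6-(propan-2-yl)-2-(prop-1-en-2-yl)-1,2,3,4,5,8-hexahydronaphthalen-1-yl]propanoate
Conditions: BCl3, CH2Cl2, −78 → −20 °C; then NaHCO3 (aq)
Reagents that add atoms: none
Why: Lewis-acid cleavage of an isopropyl ether, in which BCl3 chelated between the C11 carbonyl and the C12 oxygen releases the isopropyl group as 2-chloropropane at low temperature, a standard selective dealkylation next to a carbonyl group that should spare the methyl ester and the isopropenyl group.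

**Compound list**

1 | 2-methylcyclohex-2-en-1-one | CC1=CCCCC1=O | starting material
2 | isopropenylmagnesium bromide (prop-1-en-2-ylmagnesium bromide) | C=C(C)[Mg]Br | starting material
3 | allyl iodide (3-iodoprop-1-ene) | C=CCI | starting material
4 | bromomagnesium (3S)-2-methyl-3-(prop-1-en-2-yl)cyclohex-1-en-1-olate | C=C(C)[C@@H]1CCCC(O[Mg]Br)=C1C | intermediate
5 | (2S,3S)-2-allyl-2-methyl-3-(prop-1-en-2-yl)cyclohexan-1-one, allyl trans to isopropenyl | C=C(C)[C@@H]1CCCC(=O)[C@@]1(C)CC=C | intermediate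
6 | (5S,6S)-6-allyl-6-methyl-5-(prop-1-en-2-yl)cyclohex-2-en-1-one | C=C(C)[C@@H]1CC=CC(=O)[C@@]1(C)CC=C | intermediate
7 | (2S,3S,5R)-2-allyl-2-methyl-3-(prop-1-en-2-yl)-5-(4,4,5,5-tetramethyl-1,3,2-dioxaborolan-2-yl)cyclohexan-1-one | C=C(C)[C@@H]1C[C@@H](B2OC(C)(C)C(C)(C)O2)CC(=O)[C@@]1(C)CC=C | intermediate
8 | (2S,3S,5R)-2-methyl-3-(prop-1-en-2-yl)-5-(4,4,5,5-tetramethyl-1,3,2-dioxaborolan-2-yl)-2-[3-(4,4,5,5-tetramethyl-1,3,2-dioxaborolan-2-yl)propyl]cyclohexan-1-one | C=C(C)[C@@H]1C[C@@H](B2OC(C)(C)C(C)(C)O2)CC(=O)[C@@]1(C)CCCB3OC(C)(C)C(C)(C)O3 | intermediate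
9 | (2S,3S,5R)-5-hydroxy-2-(3-hydroxypropyl)-2-methyl-3-(prop-1-en-2-yl)cyclohexan-1-one | C=C(C)[C@@H]1C[C@@H](O)CC(=O)[C@@]1(C)CCCO | intermediate
10 | (2S,3S,5R)-5-{[tert-butyl(dimethyl)silyl]oxy}-2-(3-{[tert-butyl(dimethyl)silyl]oxy}propyl)-2-methyl-3-(prop-1-en-2-yl)cyclohexan-1-one | C=C(C)[C@@H]1C[C@@H](O[Si](C)(C)C(C)(C)C)CC(=O)[C@@]1(C)CCCO[Si](C)(C)C(C)(C)C | intermediate
11 | N'-[(1E,2S,3S,5R)-5-{[tert-butyl(dimethyl)silyl]oxy}-2-(3-{[tert-butyl(dimethyl)silyl]oxy}propyl)-2-methyl-3-(prop-1-en-2-yl)cyclohexylidene]-2,4,6-tri(propan-2-yl)benzenesulfonohydrazide | C=C(C)[C@@H]1C[C@@H](O[Si](C)(C)C(C)(C)C)C/C(=N\NS(=O)(=O)c2c(C(C)C)cc(C(C)C)cc2C(C)C)[C@@]1(C)CCCO[Si](C)(C)C(C)(C)C | intermediate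
12 | diisopropyl squarate (3,4-di(propan-2-yloxy)cyclobut-3-ene-1,2-dione) | CC(C)OC1=C(OC(C)C)C(=O)C1=O | starting material
13 | isopropylmagnesium chloride | CC(C)[Mg]Cl | starting material
14 | 4-hydroxy-2,3-di(propan-2-yloxy)-4-(propan-2-yl)cyclobut-2-en-1-one (racemic) | CC(C)OC1=C(OC(C)C)C(O)(C(C)C)C1=O | intermediate
15 | 3-(propan-2-yloxy)-4-(propan-2-yl)cyclobut-3-ene-1,2-dione | CC(C)OC1=C(C(C)C)C(=O)C1=O | intermediate
16 | [(3R,5S,6S)-3-{[tert-butyl(dimethyl)silyl]oxy}-6-(3-{[tert-butyl(dimethyl)silyl]oxy}propyl)-6-methyl-5-(prop-1-en-2-yl)cyclohex-1-en-1-yl]lithium | C=C(C)[C@@H]1C[C@@H](O[Si](C)(C)C(C)(C)C)C=C([Li])[C@@]1(C)CCCO[Si](C)(C)C(C)(C)C | intermediate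
17 | 4-[(3R,5S,6S)-3-{[tert-butyl(dimethyl)silyl]oxy}-6-(3-{[tert-butyl(dimethyl)silyl]oxy}propyl)-6-methyl-5-(prop-1-en-2-yl)cyclohex-1-en-1-yl]-4-hydroxy-3-(propan-2-yloxy)-2-(propan-2-yl)cyclobut-2-en-1-one, both epimers at the carbinol carbon | C=C(C)[C@@H]1C[C@@H](O[Si](C)(C)C(C)(C)C)C=C(C2(O)C(OC(C)C)=C(C(C)C)C2=O)[C@@]1(C)CCCO[Si](C)(C)C(C)(C)C | intermediate
18 | (5S,6S,8R)-8-{[tert-butyl(dimethyl)silyl]oxy}-5-(3-{[tert-butyl(dimethyl)silyl]oxy}propyl)-5-methyl-2-(propan-2-yl)-3-(propan-2-yloxy)-6-(prop-1-en-2-yl)-5,6,7,8-tetrahydronaphthalene-1,4-diol | C=C(C)[C@@H]1C[C@@H](O[Si](C)(C)C(C)(C)C)c2c(O)c(C(C)C)c(OC(C)C)c(O)c2[C@@]1(C)CCCO[Si](C)(C)C(C)(C)C | intermediate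
19 | (5S,6S,8R)-8-{[tert-butyl(dimethyl)silyl]oxy}-5-(3-{[tert-butyl(dimethyl)silyl]oxy}propyl)-5-methyl-2-(propan-2-yl)-3-(propan-2-yloxy)-6-(prop-1-en-2-yl)-5,6,7,8-tetrahydronaphthalene-1,4-dione | C=C(C)[C@@H]1C[C@@H](O[Si](C)(C)C(C)(C)C)C2=C(C(=O)C(OC(C)C)=C(C(C)C)C2=O)[C@@]1(C)CCCO[Si](C)(C)C(C)(C)C | intermediate
20 | (5S,6S,8R)-8-hydroxy-5-(3-hydroxypropyl)-5-methyl-2-(propan-2-yl)-3-(propan-2-yloxy)-6-(prop-1-en-2-yl)-5,6,7,8-tetrahydronaphthalene-1,4-dione | C=C(C)[C@@H]1C[C@@H](O)C2=C(C(=O)C(OC(C)C)=C(C(C)C)C2=O)[C@@]1(C)CCCO | intermediate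
21 | 3-[(1S,2S)-1-methyl-4,5,8-trioxo-6-(propan-2-yl)-7-(propan-2-yloxy)-2-(prop-1-en-2-yl)-1,2,3,4,5,8-hexahydronaphthalen-1-yl]propanoic acid | C=C(C)[C@@H]1CC(=O)C2=C(C(=O)C(OC(C)C)=C(C(C)C)C2=O)[C@@]1(C)CCC(=O)O | intermediate
22 | methyl 3-[(1S,2S)-1-methyl-4,5,8-trioxo-6-(propan-2-yl)-7-(propan-2-yloxy)-2-(prop-1-en-2-yl)-1,2,3,4,5,8-hexahydronaphthalen-1-yl]propanoate | C=C(C)[C@@H]1CC(=O)C2=C(C(=O)C(OC(C)C)=C(C(C)C)C2=O)[C@@]1(C)CCC(=O)OC | intermediate
23 | methyl 3-[(1S,2S)-7-hydroxy-1-methyl-4,5,8-trioxo-6-(propan-2-yl)-2-(prop-1-en-2-yl)-1,2,3,4,5,8-hexahydronaphthalen-1-yl]propanoate | C=C(C)[C@@H]1CC(=O)C2=C(C(=O)C(O)=C(C(C)C)C2=O)[C@@]1(C)CCC(=O)OC | target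

**Count and risks**

Total steps: 13. Longest linear sequence: 12 (steps 1–6 and 8–13); step 7 is a one-step branch that supplies 15.

Most likely to fail:

1. Step 8. The hydrazone dianion may fragment incompletely or expel the C7 silyloxy group. The hindered alkenyllithium may also be protonated by the solvent during the warm-up, or add only sluggishly because of the neighbouring quaternary C10. The fallback sets out from ketone 10 and avoids both the hydrazone and the warm-up. Enolisation towards C8 with KN(SiMe3)2 and trapping with PhNTf2 (THF, −78 °C) should give the enol triflate (3R,5S,6S)-3-{[tert-butyl(dimethyl)silyl]oxy}-6-(3-{[tert-butyl(dimethyl)silyl]oxy}propyl)-6-methyl-5-(prop-1-en-2-yl)cyclohex-1-en-1-yl trifluoromethanesulfonate F2. Stille-type stannylation (Pd(PPh3)4, Me3SnSnMe3, LiCl, THF, 60 °C) would convert it into the alkenylstannane [(3R,5S,6S)-3-{[tert-butyl(dimethyl)silyl]oxy}-6-(3-{[tert-butyl(dimethyl)silyl]oxy}propyl)-6-methyl-5-(prop-1-en-2-yl)cyclohex-1-en-1-yl](trimethyl)stannane F3. Tin–lithium exchange with MeLi at −78 °C then re-enters the route at alkenyllithium 16, which is trapped with 15 as in step 8 to give 17.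

2. Step 1. Enantioselectivity may erode with the α-branched alkenyl Grignard reagent. C-allylation of the hindered tetrasubstituted magnesium enolate may also be slow enough for proton transfer, enolate equilibration or O-allylation to compete. The fallback sets out from 1 and 2 under the same copper catalysis but separates the two bond formations. Enolate 4 is intercepted with Me3SiCl to give the isolable silyl enol ether (S)-trimethyl{[2-methyl-3-(prop-1-en-2-yl)cyclohex-1-en-1-yl]oxy}silane F1, on which the enantiomeric purity can also be measured. The lithium enolate is then regenerated regiospecifically with MeLi in THF and alkylated with 3, anti to the isopropenyl group, to return to 5.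

3. Step 13. The Lewis acid may add HCl to the isopropenyl group or trigger a cationic rearrangement there, or attack the methyl ester, in competition with ether cleavage. The fallback sets out from acid 21 and removes the isopropyl group by addition–elimination instead. Aqueous LiOH (THF, 0 °C, under argon) should displace isopropoxide from the vinylogous ester to give 3-[(1S,2S)-7-hydroxy-1-methyl-4,5,8-trioxo-6-(propan-2-yl)-2-(prop-1-en-2-yl)-1,2,3,4,5,8-hexahydronaphthalen-1-yl]propanoic acid F4. Its carboxylate, far more nucleophilic than the delocalised hydroxyquinone anion, is then methylated selectively with MeI and KHCO3 in DMF to arrive at 23.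

**Further compounds**

F1 | step 1 | (S)-trimethyl{[2-methyl-3-(prop-1-en-2-yl)cyclohex-1-en-1-yl]oxy}silane | C=C(C)[C@@H]1CCCC(O[Si](C)(C)C)=C1C
F2 | step 8 | (3R,5S,6S)-3-{[tert-butyl(dimethyl)silyl]oxy}-6-(3-{[tert-butyl(dimethyl)silyl]oxy}propyl)-6-methyl-5-(prop-1-en-2-yl)cyclohex-1-en-1-yl trifluoromethanesulfonate | C=C(C)[C@@H]1C[C@@H](O[Si](C)(C)C(C)(C)C)C=C(OS(=O)(=O)C(F)(F)F)[C@@]1(C)CCCO[Si](C)(C)C(C)(C)C
F3 | step 8 | [(3R,5S,6S)-3-{[tert-butyl(dimethyl)silyl]oxy}-6-(3-{[tert-butyl(dimethyl)silyl]oxy}propyl)-6-methyl-5-(prop-1-en-2-yl)cyclohex-1-en-1-yl](trimethyl)stannane | C=C(C)[C@@H]1C[C@@H](O[Si](C)(C)C(C)(C)C)C=C([Sn](C)(C)C)[C@@]1(C)CCCO[Si](C)(C)C(C)(C)C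
F4 | step 13 | 3-[(1S,2S)-7-hydroxy-1-methyl-4,5,8-trioxo-6-(propan-2-yl)-2-(prop-1-en-2-yl)-1,2,3,4,5,8-hexahydronaphthalen-1-yl]propanoic acid | C=C(C)[C@@H]1CC(=O)C2=C(C(=O)C(O)=C(C(C)C)C2=O)[C@@]1(C)CCC(=O)O
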